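The readings were computed with constants of no real substance; scatter was added.

Late in the ash run, at 20.0 h, mono adduct had fallen to 14.3%, so I doubted your hunch that more partner gives more of it at the end.

| setting | birch | ash | winter | autumn |
|---|---|---|---|---|
| substrate | 0.050 M | 0.050 M | 0.050 M | 0.050 M |
| partner | 0.062 M | 0.23 M | 0.300 M | 0.100 M |
| remark | run made earlier | run made earlier |  |  |
| time |  |  | 20 h | 20 h |

| run | time / h | mono adduct / % | substrate / % |
|---|---|---|---|
| birch | 5.00 | 8.0 | 79.4 |
| birch | 10.0 | 13.1 | 65.6 |
| birch | 15.0 | 16.2 | 55.4 |
| birch | 20.0 | 18.0 | 48.3 |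
| ash | 1.50 | 9.0 | 76.0 |
| ash | 4.00 | 17.4 | 50.0 |
| ash | 8.00 | 21.3 | 27.0 |
| ash | 20.0 | 14.3 | 4.8 |

(each reading ± 0.3 percentage points)

1. which of the two there is more of at the end, winter (over-reaction product / mono adduct)
2. which of the two there is more of at the end, autumn (over-reaction product / mono adduct)
3. amount of mono adduct at the end, in percent of the substrate charged, winter
4. amount of mono adduct at the end, in percent of the substrate charged, autumn

Birch and ash, at nearly equal substrate (48.3% and 50.0%), held 18.0% and 17.4% of mono adduct at different times. So I read mono adduct as a function of substrate, with c as a fraction of the substrate charged. The curve depends on the selectivity factor s, the adduct's loss constant over the substrate's.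

The symmetric case, s = 1, was my zero. It needs c(mono adduct)/(c(substrate)·ln(1/c(substrate))) to stay constant, but this rose from 0.437 in early birch to 0.981 in late ash. Mono adduct was surviving better than that. So I tried s = 0.5:

c(mono adduct) = g·(√c(substrate) − c(substrate))

made over used = g·c(substrate)/c(mono adduct)

Here g is the adduct's share of lost substrate divided by s. The same two readings gave 0.824 and 0.836, so I kept g = 0.830.

I took one partner lost per substrate lost. Second-order kinetics on ash at 8.00 h then gave k = 0.789 M⁻¹ h⁻¹. I also assumed that over-reaction product comes through mono adduct, so it is the adduct's share of lost substrate minus the adduct still present.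

Winter: c(substrate) 1.62%, mono adduct 9.21%, over-reaction product 31.6%, made over used 0.146

Autumn: c(substrate) 29.4%, mono adduct 20.6%, over-reaction product 8.70%, made over used 1.18

So I committed to more over-reaction product than mono adduct in winter, and less in autumn.

The forecast gave over-reaction product and 9.2% for winter and over-reaction product and 21% for autumn, where its autumn line read “substrate ≈ 29%, adduct ≈ 21%, over-reaction product ≈ 50%”, so it parted from me on which species leads in autumn.

Winter ended with 31.1% of over-reaction product and 9.53% of mono adduct. Autumn ended with 8.59% of over-reaction product and 20.8% of mono adduct.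

    partner + other mono adduct → bis adduct (k = 0.0670 M⁻¹ h⁻¹)
    substrate + partner → other mono adduct (k = 0.470 M⁻¹ h⁻¹)
    partner + mono adduct → bis adduct (k = 0.00820 M⁻¹ h⁻¹)
    partner + mono adduct → over-reaction product (k = 0.400 M⁻¹ h⁻¹)
    substrate + partner → mono adduct (k = 0.340 M⁻¹ h⁻¹)

At 20.0 h in winter, mono adduct was made at 0.153 of the rate at which it was used up, each step taken net. My ratio, with g and winter's own end values, came to 0.152. A neighbour flask charged with 0.12 M of partner stood at 0.905 on that ratio and held 20.9% of mono adduct at 20.0 h.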